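Delta's X stands older at the end than eta's: delta has its whole Z charge at the start, while eta receives it over 8.0 h.

| flask | D | Z | remark | time |
|---|---|---|---|---|
| spring | 0.045 M | 0.20 M (fed, over 8.0 h) | run made earlier |  |
| autumn | 0.078 M | 0.20 M (fed, over 8.0 h) | run made earlier |  |
| winter | 0.089 M | 0.20 M (fed, over 8.0 h) | run made earlier |  |
| delta | 0.060 M | 0.200 M | everything together at the start | 8.0 h |
| eta | 0.10 M | 0.200 M (fed, over 8.0 h) |  | 8.0 h |

| run | time / h | X / % |
|---|---|---|
| spring | 0.667 | 11 |
| spring | 1.33 | 29 |
| spring | 2.50 | 64 |
| spring | 4.00 | 80 |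
| spring | 8.00 | 64 |
| autumn | 0.667 | 8 |
| autumn | 2.00 | 39 |
| autumn | 4.00 | 73 |
| autumn | 6.00 | 76 |
| autumn | 8.00 | 65 |
| winter | 0.667 | 3 |
| winter | 2.00 | 33 |
| winter | 4.00 | 68 |
| winter | 6.00 | 75 |
| winter | 8.00 | 71 |

(standard deviation of a reading: 1.5 percentage points)

- the analysis behind the earlier runs scatters by 1.5 percentage points, standard deviation

- which one finishes higher in amount of X, in percent of the D charged ("neither" within 2 percentage points) (delta / eta / neither)
- amount of X at the end, in percent of the D charged, delta
- amount of X at the end, in percent of the D charged, eta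

1. Z enters the fed runs at 0.0250 M h⁻¹. Reckoned with one Z taking one D at once, X is born evenly until D is used up. Its mean age at the end is then the time less half of that span: 7.10 h in spring, 6.44 h in autumn, 6.22 h in winter.

2. The end readings over these ages give 0.0629 h⁻¹, 0.0669 h⁻¹ and 0.0551 h⁻¹. Their mean, 0.0616 h⁻¹, is the age constant of X: the first-order loss per hour of mean age, a reading with the scatter of the readings.

3. Turned round: for delta to catch eta at these mean ages, eta's constant must exceed delta's by a factor of 1.33. The constants read from the runs differ by a factor of 1.21, and one Z per D leaves eta with less spare Z than delta.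

4. My reckoning takes delta's age as 8.0 h and eta's as 6.00 h, giving delta 61.1% and eta 69.1%.

5. The forecast says eta, with delta 39% and eta 71%, reasoning that “higher D leaves less excess Z”. On delta it stands lower than my reckoning.

6. The flasks give delta 59.9% and eta 68.5%, so eta finishes higher. In delta, Z reads 70.0% of its charge at 4.00 h and 70.0% at 8.00 h, while X falls from 74.3% to 59.9% of the D charged and E reaches 40.1%. The age constant carried over those hours from 74.3% gives delta 58.1%.

    D + Z ⇌ G (K = 15.0 M⁻¹, k = 50.7 M⁻¹ h⁻¹)
    X ⇌ E (K = 1.18, k = 0.0954 h⁻¹)
    G → X (k = 6.37 h⁻¹)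

7. The neighbour flask is delta charged with 0.24 M of D, so Z covers 0.833 equiv and is the limiting reagent. That share times the survival over 8.0 h gives 50.9%. The computed flask gives 50.2%, with 0% of Z and 17% of D left.

The earlier runs and the new flask stem from a simulated flask with constants of no real substance, and the scatter is random.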